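**Retrosynthetic overview**

1. The pyran C–O bond is disconnected first. The 2H-chromene is closed in the last step from the C-prenylated, methylene-bridged dimer by dehydrogenation to a vinylogous o-quinone methide and oxa-6π electrocyclisation, the presumed biosynthetic prenyl → chromene conversion.
2. The CH2 bridge is disconnected next: C-prenyl phlorobutyrophenone (as Mannich base / o-quinone methide) plus the (R)-geranyl methyl triketone as Michael donor.
3. The (R)-triketone comes from 3-methylphloroacetophenone by catalytic enantioselective dearomative C-geranylation, which sets the only stereocentre.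
4. The monomers come from C-prenylation of phlorobutyrophenone and C-acetylation of 2-methylphloroglucinol.
5. Ring order: both carbocycles are bought as phloroglucinols (one is dearomatised in the geranylation); the pyran is the only ring formed, and it is formed last.

Assumption: phlorobutyrophenone and 2-methylphloroglucinol are taken as purchasable catalogue chemicals, and the descriptor 4R refers to the keto–enol tautomer written in the target SMILES.

**Route**

Step 1
Reactants: 1 phlorobutyrophenone (1-(2,4,6-trihydroxyphenyl)butan-1-one); 2 prenyl bromide (1-bromo-3-methylbut-2-ene)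
Product: 3 C-prenylphlorobutyrophenone (1-[2,4,6-trihydroxy-3-(3-methylbut-2-en-1-yl)phenyl]butan-1-one)
Conditions: 2 (0.9 equiv), 5% aq KOH (1.0 equiv), 0 °C, 2 h
Reagents that add atoms: none
Why: Friedel–Crafts-type C-allylation of the ambident phloroglucinolate: water as solvent steers the soft allylic bromide to carbon, both free ring positions of 1 are equivalent, and the deficit of 2 limits 3,5-diprenylation.

Step 2
Reactants: 4 methylphloroglucinol (2,4,6-trihydroxytoluene)
Product: 5 methylphloroacetophenone (1-(2,4,6-trihydroxy-3-methylphenyl)ethan-1-one)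
Conditions: Ac2O (1.05 equiv), MeSO3H (solvent), 50 °C, 1 h
Reagents that add atoms: acetic anhydride, CC(=O)OC(C)=O
Why: Friedel–Crafts C-acylation (O-acetylation/Fries pathway) in a strong protic acid; the two free positions of 4 are equivalent and the first acyl group deactivates the ring against a second.

Step 3
Reactants: 5 methylphloroacetophenone; 6 geranyl acetate ((2E)-3,7-dimethylocta-2,6-dien-1-yl acetate)
Product: 7 (4R)-2-acetyl-4-[(2E)-3,7-dimethylocta-2,6-dien-1-yl]-3,5-dihydroxy-4-methylcyclohexa-2,5-dien-1-one
Conditions: 6 (0.95 equiv), Pd2(dba)3·CHCl3 (2.5 mol %), (R,R)-ANDEN-phenyl Trost ligand (7.5 mol %), Et3N (1.0 equiv), CH2Cl2, −20 → 0 °C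
Reagents that add atoms: none
Why: Proposed new method: Pd(0) ionises 6 to the π-geranyl complex and the triethylammonium phloroglucinolate of 5 attacks its unsubstituted terminus (linear product, E-alkene kept) through the methyl-bearing ring carbon, the more electron-rich terminus of the vinylogous enolate as in the classical gem-dialkylation that gives filicinic-acid-type triketones, while O-geranyl ethers are re-ionised by Pd and funnelled to carbon, so that the chiral pocket of the Trost ligand differentiates the two faces of the prochiral nucleophile and sets the 4R quaternary centre; the closest known reaction types are the Pd-catalysed asymmetric allylic dearomatisation of naphthols and the Trost asymmetric prenylation and geranylation of prochiral oxindole and β-dicarbonyl nucleophiles, used here as a mimic of the dearomatising prenyl transfer.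

Step 4
Reactants: 3 C-prenylphlorobutyrophenone; 7 (R)-geranyl methyl triketone
Product: 10 (4R)-2-acetyl-6-{[3-butanoyl-2,4,6-trihydroxy-5-(3-methylbut-2-en-1-yl)phenyl]methyl}-4-[(2E)-3,7-dimethylocta-2,6-dien-1-yl]-3,5-dihydroxy-4-methylcyclohexa-2,5-dien-1-one, via Mannich base 8 (not isolated), via o-quinone methide 9 (not isolated)
Conditions: Me2N=CH2+ I− (1.0 equiv), MeCN, rt, 1 h; then 7 (1.0 equiv), NaOAc (1.0 equiv), 70 °C, 4 h
Reagents that add atoms: Eschenmoser's salt (N,N-dimethylmethyleneiminium iodide), C=[N+](C)C.[I-]
Why: Mannich aminomethylation at the only free aromatic carbon of 3 gives 8, which on warming loses dimethylamine to the o-quinone methide 9 that is trapped at the free ring carbon of the acidic triketone 7 (Mannich/o-quinone-methide Michael relay), so no statistical homodimers arise as with free formaldehyde and the quaternary centre is untouched.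

Step 5
Reactants: 10 prenylated methylene-bridged dimer
Product: 12 CNP0203748.1 ((4R)-2-acetyl-6-[(6-butanoyl-5,7-dihydroxy-2,2-dimethyl-2H-chromen-8-yl)methyl]-4-[(2E)-3,7-dimethylocta-2,6-dien-1-yl]-3,5-dihydroxy-4-methylcyclohexa-2,5-dien-1-one), via vinylogous o-quinone methide 11 (not isolated)
Conditions: DDQ (1.05 equiv), PhMe, 0 °C → rt, 1 h
Reagents that add atoms: none
Why: Biomimetic DDQ cyclodehydrogenation: hydride abstraction from the benzylic and allylic CH2 of the prenyl group gives the vinylogous o-quinone methide 11, which closes by oxa-6π electrocyclisation through the more acidic oxygen para to the butanoyl group to the 2,2-dimethyl-2H-chromene (closure through a chelated ortho oxygen would give the 8-butanoyl isomer as the minor product), while the isolated geranyl alkenes, the β-triketone and the quaternary centre are not touched at 0 °C.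

**Compound list**

1 | phlorobutyrophenone, 1-(2,4,6-trihydroxyphenyl)butan-1-one | CCCC(=O)c1c(O)cc(O)cc1O | starting material
2 | prenyl bromide, 1-bromo-3-methylbut-2-ene | CC(C)=CCBr | starting material
3 | 1-[2,4,6-trihydroxy-3-(3-methylbut-2-en-1-yl)phenyl]butan-1-one | CCCC(=O)c1c(O)cc(O)c(CC=C(C)C)c1O | intermediate
4 | methylphloroglucinol, 2,4,6-trihydroxytoluene | Cc1c(O)cc(O)cc1O | starting material
5 | 1-(2,4,6-trihydroxy-3-methylphenyl)ethan-1-one | CC(=O)c1c(O)cc(O)c(C)c1O | intermediate
6 | geranyl acetate, (2E)-3,7-dimethylocta-2,6-dien-1-yl acetate | CC(=O)OC/C=C(\C)CCC=C(C)C | starting material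
7 | (4R)-2-acetyl-4-[(2E)-3,7-dimethylocta-2,6-dien-1-yl]-3,5-dihydroxy-4-methylcyclohexa-2,5-dien-1-one | O=C1C=C(O)[C@@](C)(C/C=C(\C)CCC=C(C)C)C(O)=C1C(C)=O | intermediate
8 | Mannich base, 1-[3-[(dimethylamino)methyl]-2,4,6-trihydroxy-5-(3-methylbut-2-en-1-yl)phenyl]butan-1-one | CCCC(=O)c1c(O)c(CN(C)C)c(O)c(CC=C(C)C)c1O | intermediate
9 | o-quinone methide, 4-butanoyl-3,5-dihydroxy-6-methylidene-2-(3-methylbut-2-en-1-yl)cyclohexa-2,4-dien-1-one | CCCC(=O)C1=C(O)C(=C)C(=O)C(CC=C(C)C)=C1O | intermediate
10 | (4R)-2-acetyl-6-{[3-butanoyl-2,4,6-trihydroxy-5-(3-methylbut-2-en-1-yl)phenyl]methyl}-4-[(2E)-3,7-dimethylocta-2,6-dien-1-yl]-3,5-dihydroxy-4-methylcyclohexa-2,5-dien-1-one | CCCC(=O)c1c(O)c(CC=C(C)C)c(O)c(CC2=C(O)[C@@](C)(C/C=C(\C)CCC=C(C)C)C(O)=C(C(C)=O)C2=O)c1O | intermediate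
11 | vinylogous o-quinone methide, (4R)-2-acetyl-6-{[3-butanoyl-2,4-dihydroxy-5-(3-methylbut-2-en-1-ylidene)-6-oxocyclohexa-1,3-dien-1-yl]methyl}-4-[(2E)-3,7-dimethylocta-2,6-dien-1-yl]-3,5-dihydroxy-4-methylcyclohexa-2,5-dien-1-one | CCCC(=O)C1=C(O)C(=CC=C(C)C)C(=O)C(CC2=C(O)[C@@](C)(C/C=C(\C)CCC=C(C)C)C(O)=C(C(C)=O)C2=O)=C1O | intermediate
12 | CNP0203748.1, (4R)-2-acetyl-6-[(6-butanoyl-5,7-dihydroxy-2,2-dimethyl-2H-chromen-8-yl)methyl]-4-[(2E)-3,7-dimethylocta-2,6-dien-1-yl]-3,5-dihydroxy-4-methylcyclohexa-2,5-dien-1-one | CCCC(=O)c1c(O)c2c(c(CC3=C(O)[C@@](C)(C/C=C(\C)CCC=C(C)C)C(O)=C(C(C)=O)C3=O)c1O)OC(C)(C)C=C2 | target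

**Step count and risks**

Total step count: 5. Longest linear sequence: 4 (4 → 5 → 7 → 10 → 12).

The three steps most likely to fail, with the likeliest first, are step 3, step 5 and step 4; they are discussed in step order.

Step 3 (dearomative geranylation) carries three risks:
- The free C-5 position of 5 may compete with the methyl-bearing carbon, giving the aromatic C-geranyl isomer.
- The π-geranyl complex may partly scramble E/Z.
- The sense and level of induction are unknown; the ligand antipode is fixed after the first run by ECD or X-ray.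

The fallback sets out from 5 and comes back at 7. It gives up asymmetric catalysis for a classical alkylation plus resolution. Compound 5 is alkylated with geranyl bromide and NaOMe in MeOH at 0 °C, the conditions under which mono-C-alkyl acylphloroglucinols are known to undergo gem-dialkylation. Aqueous NaHCO3 extracts the strongly acidic racemic triketone F1 away from the aromatic and O-alkylated isomers. Preparative chiral SFC then separates F1 into 7 and the unwanted (4S)-enantiomer F2, which is discarded.

Step 4 (bridge formation) may fail because the o-quinone methide 9 oligomerises or because retro-Mannich exchange scrambles the partners. The fallback sets out from 7 and comes back at 10, with the polarity of the coupling reversed. Eschenmoser's salt in CH2Cl2 at 0 °C converts 7 at its free ring carbon into the triketone Mannich base F3. Warmed with 3 (1.5 equiv) and NaOAc in dioxane at 50 °C, F3 loses dimethylamine to the 2-methylidene trione F4. This strong Michael acceptor is captured by the single free aromatic carbon of 3 in a Friedel–Crafts-type conjugate addition, giving 10.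

Step 5 (late-stage cyclodehydrogenation) carries two risks:
- Closure through the ortho oxygen would give the 8-butanoyl regioisomer, which may be hard to separate from 12. I cannot secure the regiochemistry in advance, since both closure patterns occur among natural congeners.
- DDQ may attack the doubly activated bridging CH2.

The fallback sets out from 1 and comes back at 12. It builds the pyran on the monomer with the ring oxygen fixed beforehand:
- 3-Chloro-3-methylbut-1-yne (K2CO3, KI, cat. CuCl, acetone, 50 °C) alkylates only the non-chelated, most acidic 4-hydroxyl of 1, giving the aryl propargyl ether F5.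
- Heating F5 in xylene at 140 °C triggers aromatic Claisen rearrangement, 1,5-H shift and the same oxa-6π electrocyclisation. The two ortho carbons are equivalent, so the chromene F6 can only carry its ring oxygen para to the butanoyl group.
- Eschenmoser's salt aminomethylates F6 at C-8 to the chromene Mannich base F7.
- Heated with 7 and NaOAc in MeCN at 70 °C, F7 gives the chromene o-quinone methide F8, and Michael addition of 7 delivers 12.

Further compounds

F1 | step 3 | racemic 2-acetyl-4-[(2E)-3,7-dimethylocta-2,6-dien-1-yl]-3,5-dihydroxy-4-methylcyclohexa-2,5-dien-1-one | O=C1C=C(O)C(C)(C/C=C(\C)CCC=C(C)C)C(O)=C1C(C)=O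
F2 | step 3 | (4S)-2-acetyl-4-[(2E)-3,7-dimethylocta-2,6-dien-1-yl]-3,5-dihydroxy-4-methylcyclohexa-2,5-dien-1-one, the enantiomer of 7 | O=C1C=C(O)[C@](C)(C/C=C(\C)CCC=C(C)C)C(O)=C1C(C)=O
F3 | step 4 | (4R)-2-acetyl-6-[(dimethylamino)methyl]-4-[(2E)-3,7-dimethylocta-2,6-dien-1-yl]-3,5-dihydroxy-4-methylcyclohexa-2,5-dien-1-one | CN(C)CC1=C(O)[C@@](C)(C/C=C(\C)CCC=C(C)C)C(O)=C(C(C)=O)C1=O
F4 | step 4 | (4S)-2-acetyl-4-[(2E)-3,7-dimethylocta-2,6-dien-1-yl]-3-hydroxy-4-methyl-6-methylidenecyclohex-2-ene-1,5-dione (same spatial arrangement as in 7; only the CIP priorities change) | C=C1C(=O)[C@@](C)(C/C=C(\C)CCC=C(C)C)C(O)=C(C(C)=O)C1=O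
F5 | step 5 | 1-{2,6-dihydroxy-4-[(2-methylbut-3-yn-2-yl)oxy]phenyl}butan-1-one | CCCC(=O)c1c(O)cc(OC(C)(C)C#C)cc1O
F6 | step 5 | 1-(5,7-dihydroxy-2,2-dimethyl-2H-chromen-6-yl)butan-1-one | CCCC(=O)c1c(O)cc2OC(C)(C)C=Cc2c1O
F7 | step 5 | 1-{8-[(dimethylamino)methyl]-5,7-dihydroxy-2,2-dimethyl-2H-chromen-6-yl}butan-1-one | CCCC(=O)c1c(O)c(CN(C)C)c2OC(C)(C)C=Cc2c1O
F8 | step 5 | 6-butanoyl-5-hydroxy-2,2-dimethyl-8-methylidene-2H-chromen-7(8H)-one | CCCC(=O)C1=C(O)C2=C(OC(C)(C)C=C2)C(=C)C1=O
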